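**Retrosynthetic overview** (hydrindenone numbering: C1–C3 = ring CH2 groups, C3a = methyl-bearing carbon next to the C4 ketone, C5 and C6 = enone carbons, C7 = CH2, C7a = second methyl-bearing carbon)
1. The cyclohexenone is opened at C5=C6 (reductive aldol, then dehydration); the C6 side-chain ketone comes from a 1,1-disubstituted alkene, and the C3a methyl from enolate methylation of a cyclopentyl ynone.
2. Enabling feature: the ketone carbon C4 sits on ring-fusion carbon C3a, directly beside C7a. Counting C4 into the five-membered ring C1–C2–C3–C3a–C7a gives a cyclohexanone, so the cyclopentane is made by a 1,2-shift of C7a from C4 to C3a in a 2-chlorocyclohexanone after an alkynyl group has added to C4.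
3. C7a is set by a Pd-catalysed decarboxylative asymmetric allylation, which also joins the chroman fragment to the carbocycle.
4. The chroman C2 center comes from an enantioselective domino Wacker cyclisation/carbonylation of an alkenylphenol; its ester is homologated to a 2-substituted allylic alcohol.
5. Ring order: arene (bought) → dihydropyran ring of the chroman → cyclohexanone (bought) → cyclopentane by ring contraction → cyclohexenone by aldol closure.

Key step: step 9

Remark: Chr = (2S)-6-methoxy-2,8-dimethyl-3,4-dihydro-2H-chromen-2-yl. The sense of induction of (S,S)-Bn-BOXAX (step 2) and (S)-t-BuPHOX (step 7) is assumed from the closest known substrates; if either proves opposite, the enantiomeric ligand is used.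

**Step 1**
Reactants: 1 4-methoxy-2,6-dimethylphenol; 2 3-chloro-2-methylprop-1-ene
Product: 4 4-methoxy-2-methyl-6-(3-methylbut-3-en-1-yl)phenol, via benzylic dianion 3 (not isolated)
Conditions: n-BuLi (2.2 equiv), KOt-Bu (2.2 equiv), heptane, reflux; then 2, THF, −78 °C to rt; aq NH4Cl
Reagents that add atoms: none
Why: Phenoxide-directed lateral (benzylic) metalation by the n-BuLi/KOt-Bu superbase gives a C,O-dianion whose carbanion is alkylated by the allylic chloride (directed lateral metalation–SN2 alkylation); the two methyl groups are equivalent and no stereocenter is formed.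

**Step 2**
Reactants: 4 4-methoxy-2-methyl-6-(3-methylbut-3-en-1-yl)phenol
Product: 5 methyl [(2S)-6-methoxy-2,8-dimethyl-3,4-dihydro-2H-chromen-2-yl]acetate (Chr-CH2CO2Me)
Conditions: Pd(OCOCF3)2 (5 mol %), (S,S)-Bn-BOXAX (20 mol %), p-benzoquinone (4 equiv), CO (1 atm), MeOH, rt
Reagents that add atoms: carbon monoxide, [C-]#[O+]; methanol, CO
Why: Enantioselective domino Wacker cyclisation/carbonylation: ligated divalent palladium activates the alkene for 6-exo-trig oxypalladation by the phenol, the BOXAX ligand choosing the alkene face and so setting the quaternary chroman C2, and the alkylpalladium (no β-hydrogen) inserts CO and is cleaved by methanol while benzoquinone reoxidises zerovalent palladium.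

**Step 3**
Reactants: 5 Chr-CH2CO2Me
Product: 7 trimethyl[2-(Chr-methyl)prop-2-en-1-yl]silane, via bis(silylmethyl) carbinol 6 (not isolated)
Conditions: Me3SiCH2MgCl (3 equiv), CeCl3 (3 equiv), THF, −78 °C to rt; then silica gel, CH2Cl2, rt
Reagents that add atoms: (trimethylsilyl)methylmagnesium chloride, C[Si](C)(C)C[Mg]Cl
Why: Double addition of the weakly basic organocerium reagent to the ester followed by Peterson elimination of the β-hydroxysilane gives the 2-substituted allylsilane without enolising the β-aryloxy ester; no stereocenter is formed.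

**Step 4**
Reactants: 7 trimethyl[2-(Chr-methyl)prop-2-en-1-yl]silane
Product: 9 2-(Chr-methyl)prop-2-en-1-ol, via epoxysilane 8 (not isolated)
Conditions: mCPBA (1.1 equiv), CH2Cl2, −20 °C; then AcOH (cat.), MeOH, rt
Reagents that add atoms: 3-chloroperoxybenzoic acid, OOC(=O)c1cccc(Cl)c1
Why: Epoxidation of the electron-rich allylsilane and acid-triggered opening of the β-silyl epoxide with loss of silicon (allylsilane-to-allylic-alcohol transposition) gives the 2-substituted allylic alcohol; the epoxide stereocenter is transient.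

**Step 5**
Reactants: 9 2-(Chr-methyl)prop-2-en-1-ol; 10 methyl 2-oxocyclohexane-1-carboxylate
Product: 11 2-(Chr-methyl)prop-2-en-1-yl 2-oxocyclohexane-1-carboxylate
Conditions: DMAP (0.3 equiv), toluene, reflux, 4 Å molecular sieves
Reagents that add atoms: none
Why: DMAP-catalysed transesterification of the enolisable β-keto ester with removal of methanol installs the allyl ester needed for step 7; the α-carbon is configurationally labile.

**Step 6**
Reactants: 11 2-(Chr-methyl)prop-2-en-1-yl 2-oxocyclohexane-1-carboxylate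
Product: 12 2-(Chr-methyl)prop-2-en-1-yl 1-methyl-2-oxocyclohexane-1-carboxylate (both C1 epimers)
Conditions: MeI, K2CO3, acetone, 50 °C
Reagents that add atoms: iodomethane, CI
Why: C-Alkylation of the β-keto ester enolate gives the α-quaternary ester as an epimer mixture, which is harmless because this center is erased in step 7.

**Step 7**
Reactants: 12 2-(Chr-methyl)prop-2-en-1-yl 1-methyl-2-oxocyclohexane-1-carboxylate
Product: 13 (2S)-2-methyl-2-[2-(Chr-methyl)prop-2-en-1-yl]cyclohexan-1-one
Conditions: Pd2(dba)3 (2.5 mol %), (S)-t-BuPHOX (6.25 mol %), toluene, 30 °C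
Reagents that add atoms: none
Why: Decarboxylative asymmetric allylic alkylation (Tsuji allylation): oxidative addition to zerovalent palladium, loss of CO2 and C–C bond formation within the PHOX-ligated π-allylpalladium enolate convert both ester epimers into one ketone, the ligand setting the quaternary carbon (future C7a) as S.

**Step 8**
Reactants: 13 (2S)-2-methyl-2-[2-(Chr-methyl)prop-2-en-1-yl]cyclohexan-1-one
Product: 15 (6S)-2-chloro-6-methyl-6-[2-(Chr-methyl)prop-2-en-1-yl]cyclohexan-1-one (both C2 epimers), via lithium enolate 14 (not isolated)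
Conditions: LiN(i-Pr)2 (1.1 equiv), THF, −78 °C; then NCS, −78 to −40 °C
Reagents that add atoms: N-chlorosuccinimide, O=C1CCC(=O)N1Cl
Why: Deprotonation at the only enolisable position and electrophilic chlorination of the enolate place the leaving group next to the carbonyl; the C–Cl center is formed as an epimer mixture, and both epimers serve in step 9 because this carbon is enolised again in step 10.

**Step 9**
Reactants: 15 (6S)-2-chloro-6-methyl-6-[2-(Chr-methyl)prop-2-en-1-yl]cyclohexan-1-one; 16 trimethyl[(2-methylbut-3-yn-2-yl)oxy]silane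
Product: 18 1-{(2S)-2-methyl-2-[2-(Chr-methyl)prop-2-en-1-yl]cyclopentyl}-4-methyl-4-(trimethylsilyloxy)pent-2-yn-1-one (both C1 epimers), via chlorohydrin bromomagnesium alkoxide 17 (not isolated)
Conditions: 16 (1.05 equiv), EtMgBr (1.05 equiv), THF, 40 °C; add 15, 0 °C to rt; then toluene, 85 °C
Reagents that add atoms: none
Why: The magnesium acetylide adds to the ketone carbon anti to the C–Cl bond (polar Felkin–Anh control) to give the cis-chlorohydrin alkoxide 17; on heating, in the chair with C–Cl equatorial, the ring bond from the carbinol carbon to the quaternary carbon is antiperiplanar to C–Cl and shifts to the chlorine-bearing carbon as chloride leaves and the alkoxide becomes the ynone C=O. This is the semipinacol (quasi-Favorskii) rearrangement of a 2-halocyclohexanol metal alkoxide, the classical ring contraction of Grignard adducts of 2-chlorocyclohexanones to acylcyclopentanes. The cyclopentane is closed by the 1,2-alkyl shift itself (ring contraction with inversion at the C–Cl carbon, not an exo or endo cyclisation), which expels the former carbonyl carbon from the ring as C4 and forms the C3a–C7a bond. The migrating quaternary carbon (future C7a) keeps the configuration set in step 7, since 1,2-shifts proceed with retention at the migrating center, and the new CH center (future C3a) may form as a mixture because it is enolised in step 10. The step needs ring-bond migration to win over alkynyl migration, epoxide closure and enolisation: a fully substituted sp3 carbon migrates far better than an sp carbon, the cis relation of O and Cl leaves no antiperiplanar oxygen for epoxide formation, the carbinol carbon has no hydrogen to shift, and the weakly basic magnesium acetylide should add to the activated α-chloro ketone faster than it deprotonates it.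

**Step 10**
Reactants: 18 1-{(2S)-2-methyl-2-[2-(Chr-methyl)prop-2-en-1-yl]cyclopentyl}-4-methyl-4-(trimethylsilyloxy)pent-2-yn-1-one
Product: 20 1-{(1S,2S)-1,2-dimethyl-2-[2-(Chr-methyl)prop-2-en-1-yl]cyclopentyl}-4-methyl-4-(trimethylsilyloxy)pent-2-yn-1-one, via lithium enolate 19 (not isolated)
Conditions: LiN(SiMe3)2 (1.2 equiv), THF, −78 °C; then MeI (5 equiv), DMPU, −78 to −30 °C
Reagents that add atoms: iodomethane, CI
Why: Deprotonation of the only α-hydrogen and methylation of the exocyclic enolate (ketone enolate alkylation); iodomethane is expected to approach anti to the larger CH2 side chain of the neighbouring quaternary carbon, whose methyl takes the inside position to minimise allylic strain, so the two methyl groups become cis (1S,2S).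

**Step 11**
Reactants: 20 1-{(1S,2S)-1,2-dimethyl-2-[2-(Chr-methyl)prop-2-en-1-yl]cyclopentyl}-4-methyl-4-(trimethylsilyloxy)pent-2-yn-1-one
Product: 22 1-[(1S,2S)-2-(3-Chr-2-oxopropyl)-1,2-dimethylcyclopentyl]-4-methyl-4-(trimethylsilyloxy)pent-2-yn-1-one, via ozonide 21 (not isolated)
Conditions: O3 (1.05 equiv as a titrated CH2Cl2 solution), CH2Cl2, −78 °C; then Me2S, −78 °C to rt
Reagents that add atoms: ozone, [O-][O+]=O
Why: Ozonolysis of the only electron-rich alkene (the conjugated triple bond reacts far more slowly) with reductive work-up unmasks the side-chain ketone under neutral conditions; no stereocenter is formed.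

**Step 12**
Reactants: 22 1-[(1S,2S)-2-(3-Chr-2-oxopropyl)-1,2-dimethylcyclopentyl]-4-methyl-4-(trimethylsilyloxy)pent-2-yn-1-one
Product: 23 (2Z)-1-[(1S,2S)-2-(3-Chr-2-oxopropyl)-1,2-dimethylcyclopentyl]-4-methyl-4-(trimethylsilyloxy)pent-2-en-1-one
Conditions: H2 (1 atm), Pd/CaCO3 poisoned with Pb(OAc)2, quinoline, EtOAc, rt
Reagents that add atoms: none
Why: Semihydrogenation of the alkyne over the poisoned palladium catalyst stops at the (Z)-enone needed for the conjugate reduction of step 13; no stereocenter is formed.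

**Step 13**
Reactants: 23 (2Z)-1-[(1S,2S)-2-(3-Chr-2-oxopropyl)-1,2-dimethylcyclopentyl]-4-methyl-4-(trimethylsilyloxy)pent-2-en-1-one
Product: 25 (3aS,7aS)-6-(Chr-methyl)-6-hydroxy-3a,7a-dimethyl-5-[2-methyl-2-(trimethylsilyloxy)propyl]octahydro-4H-inden-4-one (C5/C6 epimers), via copper enolate 24 (not isolated)
Conditions: [(Ph3P)CuH]6 (0.35 equiv), toluene, −40 to 0 °C; aq NH4Cl
Reagents that add atoms: none
Why: Reductive aldol cyclisation: conjugate hydride transfer from the copper hydride forms the enolate only at the enone α-carbon, which closes onto the side-chain ketone in a 6-(enolendo)-exo-trig aldol; the cis ring fusion follows from the cis arms on the cyclopentane, the new C5 and C6 centers are removed in step 14, and the neutral conditions avoid enolising the CH2 next to the chroman, which would open the aryl ether by retro-oxa-Michael.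

**Step 14**
Reactants: 25 (3aS,7aS)-6-(Chr-methyl)-6-hydroxy-3a,7a-dimethyl-5-[2-methyl-2-(trimethylsilyloxy)propyl]octahydro-4H-inden-4-one
Product: 27 (3aS,7aS)-6-(Chr-methyl)-3a,7a-dimethyl-5-[2-methyl-2-(trimethylsilyloxy)propyl]-1,2,3,3a,7,7a-hexahydro-4H-inden-4-one, via mesylate 26 (not isolated)
Conditions: MsCl, Et3N, DMAP (cat.), CH2Cl2, 0 °C; then DBU, rt
Reagents that add atoms: none
Why: Sulfonylation of the tertiary aldol hydroxyl and E1cB elimination through the only enolisable α-position (C5) give the tetrasubstituted enone (aldol dehydration); the two transient stereocenters disappear and the quaternary centers are untouched.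

**Step 15**
Reactants: 27 (3aS,7aS)-6-(Chr-methyl)-3a,7a-dimethyl-5-[2-methyl-2-(trimethylsilyloxy)propyl]-1,2,3,3a,7,7a-hexahydro-4H-inden-4-one
Product: 28 (3aS,7aS)-5-(2-hydroxy-2-methylpropyl)-6-(Chr-methyl)-3a,7a-dimethyl-1,2,3,3a,7,7a-hexahydro-4H-inden-4-one (CNP0224132.2)
Conditions: citric acid (cat.), MeOH, rt
Reagents that add atoms: none
Why: Mild acid methanolysis of the tertiary trimethylsilyl ether frees the alcohol without affecting the enone, the chroman or any stereocenter.

**Compound list**
1 | 4-methoxy-2,6-dimethylphenol | COc1cc(C)c(O)c(C)c1 | starting material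
2 | 3-chloro-2-methylprop-1-ene | CC(=C)CCl | starting material
3 | benzylic dianion of 1, dipotassium salt (not isolated) | COc1cc(C)c([O-])c([CH2-])c1.[K+].[K+] | intermediate
4 | 4-methoxy-2-methyl-6-(3-methylbut-3-en-1-yl)phenol | COc1cc(C)c(O)c(CCC(C)=C)c1 | intermediate
5 | methyl [(2S)-6-methoxy-2,8-dimethyl-3,4-dihydro-2H-chromen-2-yl]acetate | COc1cc(C)c2c(c1)CC[C@@](C)(CC(=O)OC)O2 | intermediate
6 | 1-Chr-2-[(trimethylsilyl)methyl]-3-(trimethylsilyl)propan-2-ol (not isolated) | COc1cc(C)c2c(c1)CC[C@@](C)(CC(O)(C[Si](C)(C)C)C[Si](C)(C)C)O2 | intermediate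
7 | trimethyl[2-(Chr-methyl)prop-2-en-1-yl]silane | COc1cc(C)c2c(c1)CC[C@@](C)(CC(=C)C[Si](C)(C)C)O2 | intermediate
8 | 2-(Chr-methyl)-2-[(trimethylsilyl)methyl]oxirane (not isolated) | COc1cc(C)c2c(c1)CC[C@@](C)(CC1(C[Si](C)(C)C)CO1)O2 | intermediate
9 | 2-(Chr-methyl)prop-2-en-1-ol | COc1cc(C)c2c(c1)CC[C@@](C)(CC(=C)CO)O2 | intermediate
10 | methyl 2-oxocyclohexane-1-carboxylate | COC(=O)C1CCCCC1=O | starting material
11 | 2-(Chr-methyl)prop-2-en-1-yl 2-oxocyclohexane-1-carboxylate | COc1cc(C)c2c(c1)CC[C@@](C)(CC(=C)COC(=O)C1CCCCC1=O)O2 | intermediate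
12 | 2-(Chr-methyl)prop-2-en-1-yl 1-methyl-2-oxocyclohexane-1-carboxylate | COc1cc(C)c2c(c1)CC[C@@](C)(CC(=C)COC(=O)C1(C)CCCCC1=O)O2 | intermediate
13 | (2S)-2-methyl-2-[2-(Chr-methyl)prop-2-en-1-yl]cyclohexan-1-one | COc1cc(C)c2c(c1)CC[C@@](C)(CC(=C)C[C@]1(C)CCCCC1=O)O2 | intermediate
14 | lithium enolate of 13 (not isolated) | COc1cc(C)c2c(c1)CC[C@@](C)(CC(=C)C[C@]1(C)CCCC=C1O[Li])O2 | intermediate
15 | (6S)-2-chloro-6-methyl-6-[2-(Chr-methyl)prop-2-en-1-yl]cyclohexan-1-one | COc1cc(C)c2c(c1)CC[C@@](C)(CC(=C)C[C@]1(C)CCCC(Cl)C1=O)O2 | intermediate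
16 | trimethyl[(2-methylbut-3-yn-2-yl)oxy]silane | C#CC(C)(C)O[Si](C)(C)C | starting material
17 | bromomagnesium alkoxide of the alkynyl chlorohydrin (not isolated) | COc1cc(C)c2c(c1)CC[C@@](C)(CC(=C)C[C@]1(C)CCCC(Cl)C1(O[Mg]Br)C#CC(C)(C)O[Si](C)(C)C)O2 | intermediate
18 | 1-{(2S)-2-methyl-2-[2-(Chr-methyl)prop-2-en-1-yl]cyclopentyl}-4-methyl-4-(trimethylsilyloxy)pent-2-yn-1-one | COc1cc(C)c2c(c1)CC[C@@](C)(CC(=C)C[C@]1(C)CCCC1C(=O)C#CC(C)(C)O[Si](C)(C)C)O2 | intermediate
19 | lithium enolate of 18 (not isolated) | COc1cc(C)c2c(c1)CC[C@@](C)(CC(=C)C[C@]1(C)CCCC1=C(O[Li])C#CC(C)(C)O[Si](C)(C)C)O2 | intermediate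
20 | 1-{(1S,2S)-1,2-dimethyl-2-[2-(Chr-methyl)prop-2-en-1-yl]cyclopentyl}-4-methyl-4-(trimethylsilyloxy)pent-2-yn-1-one | COc1cc(C)c2c(c1)CC[C@@](C)(CC(=C)C[C@]1(C)CCC[C@]1(C)C(=O)C#CC(C)(C)O[Si](C)(C)C)O2 | intermediate
21 | ozonide (1,2,4-trioxolane) of 20 (not isolated) | COc1cc(C)c2c(c1)CC[C@@](C)(CC1(C[C@]3(C)CCC[C@]3(C)C(=O)C#CC(C)(C)O[Si](C)(C)C)OCOO1)O2 | intermediate
22 | 1-[(1S,2S)-2-(3-Chr-2-oxopropyl)-1,2-dimethylcyclopentyl]-4-methyl-4-(trimethylsilyloxy)pent-2-yn-1-one | COc1cc(C)c2c(c1)CC[C@@](C)(CC(=O)C[C@]1(C)CCC[C@]1(C)C(=O)C#CC(C)(C)O[Si](C)(C)C)O2 | intermediate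
23 | (2Z)-1-[(1S,2S)-2-(3-Chr-2-oxopropyl)-1,2-dimethylcyclopentyl]-4-methyl-4-(trimethylsilyloxy)pent-2-en-1-one | COc1cc(C)c2c(c1)CC[C@@](C)(CC(=O)C[C@]1(C)CCC[C@]1(C)C(=O)/C=C\C(C)(C)O[Si](C)(C)C)O2 | intermediate
24 | copper enolate of the reduced enone, phosphine ligands not drawn (not isolated) | COc1cc(C)c2c(c1)CC[C@@](C)(CC(=O)C[C@]1(C)CCC[C@]1(C)C(O[Cu])=CCC(C)(C)O[Si](C)(C)C)O2 | intermediate
25 | (3aS,7aS)-6-(Chr-methyl)-6-hydroxy-3a,7a-dimethyl-5-[2-methyl-2-(trimethylsilyloxy)propyl]octahydro-4H-inden-4-one | COc1cc(C)c2c(c1)CC[C@@](C)(CC1(O)C[C@]3(C)CCC[C@]3(C)C(=O)C1CC(C)(C)O[Si](C)(C)C)O2 | intermediate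
26 | methanesulfonate of 25 (not isolated) | COc1cc(C)c2c(c1)CC[C@@](C)(CC1(OS(C)(=O)=O)C[C@]3(C)CCC[C@]3(C)C(=O)C1CC(C)(C)O[Si](C)(C)C)O2 | intermediate
27 | (3aS,7aS)-6-(Chr-methyl)-3a,7a-dimethyl-5-[2-methyl-2-(trimethylsilyloxy)propyl]-1,2,3,3a,7,7a-hexahydro-4H-inden-4-one | COc1cc(C)c2c(c1)CC[C@@](C)(CC1=C(CC(C)(C)O[Si](C)(C)C)C(=O)[C@@]3(C)CCC[C@@]3(C)C1)O2 | intermediate
28 | (3aS,7aS)-5-(2-hydroxy-2-methylpropyl)-6-{[(2S)-6-methoxy-2,8-dimethyl-3,4-dihydro-2H-chromen-2-yl]methyl}-3a,7a-dimethyl-1,2,3,3a,7,7a-hexahydro-4H-inden-4-one | COc1cc(C)c2c(c1)CC[C@@](C)(CC1=C(CC(C)(C)O)C(=O)[C@@]3(C)CCC[C@@]3(C)C1)O2 | target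

**Step count:** 15 steps in total; longest linear sequence 15 steps (1 to 28).

**Steps most likely to fail**

Step 9. The acetylide may deprotonate the α-chloro ketone instead of adding, or the minor trans-chlorohydrin may close to the epoxide instead of rearranging. Fallback, setting out from 13 and returning at 18: 13 is formylated (NaH, ethyl formate) to the (6S)-2-(hydroxymethylene) ketone F1. Deformylative diazo transfer (methanesulfonyl azide, Et3N) gives the α-diazo ketone F2. Photochemical Wolff rearrangement (365 nm) in the presence of N,O-dimethylhydroxylamine contracts the ring and traps the ketene as the cyclopentane Weinreb amide F3. Addition of the lithium acetylide of 16 to F3 gives 18.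

Step 10. Facial selectivity in the methylation of the hindered exocyclic enolate may be poor, and O-methylation may compete. Fallback, setting out from 13 and returning at 20, in which the C3a center is set by the stereospecific shift instead of an alkylation: 13 is methylated at the free α-position (LiN(i-Pr)2, MeI) to the 2,6-dimethyl ketone F4. Enolate chlorination (LiN(i-Pr)2, NCS) gives the tertiary chloride as two epimers, and the (2S,6S) epimer F5 (chlorine cis to the allylic side chain) is separated by chromatography. Treating F5 with the magnesium acetylide of 16 and heating, as in step 9, gives the chlorohydrin bromomagnesium alkoxide F6, which contracts with inversion at the C–Cl carbon directly to 20.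

Step 13. The copper enolate may be protonated or over-reduced before it closes onto the hindered ketone, which is flanked by two neopentyl-type CH2 groups. Fallback, setting out from 23 and returning at 25: conjugate hydrosilylation of 23 (Et3SiH, RhCl(PPh3)3 cat.) gives the triethylsilyl enol ether F7 regiospecifically. An intramolecular Mukaiyama aldol addition of F7 (BF3·OEt2, CH2Cl2, −78 °C) closes the ring to 25 after aqueous work-up, again without a basic enolate next to the chroman.

**Further compounds**
F1 | step 9 | (6S)-2-(hydroxymethylene)-6-methyl-6-[2-(Chr-methyl)prop-2-en-1-yl]cyclohexan-1-one | COc1cc(C)c2c(c1)CC[C@@](C)(CC(=C)C[C@]1(C)CCCC(=CO)C1=O)O2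
F2 | step 9 | (6S)-2-diazo-6-methyl-6-[2-(Chr-methyl)prop-2-en-1-yl]cyclohexan-1-one | COc1cc(C)c2c(c1)CC[C@@](C)(CC(=C)C[C@]1(C)CCCC(=[N+]=[N-])C1=O)O2
F3 | step 9 | (2S)-N-methoxy-N,2-dimethyl-2-[2-(Chr-methyl)prop-2-en-1-yl]cyclopentane-1-carboxamide | COc1cc(C)c2c(c1)CC[C@@](C)(CC(=C)C[C@]1(C)CCCC1C(=O)N(C)OC)O2
F4 | step 10 | (2S)-2,6-dimethyl-2-[2-(Chr-methyl)prop-2-en-1-yl]cyclohexan-1-one | COc1cc(C)c2c(c1)CC[C@@](C)(CC(=C)C[C@]1(C)CCCC(C)C1=O)O2
F5 | step 10 | (2S,6S)-2-chloro-2,6-dimethyl-6-[2-(Chr-methyl)prop-2-en-1-yl]cyclohexan-1-one | COc1cc(C)c2c(c1)CC[C@@](C)(CC(=C)C[C@]1(C)CCC[C@@](Cl)(C)C1=O)O2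
F6 | step 10 | bromomagnesium alkoxide of the alkynyl adduct of F5 | COc1cc(C)c2c(c1)CC[C@@](C)(CC(=C)C[C@]1(C)CCC[C@@](Cl)(C)C1(O[Mg]Br)C#CC(C)(C)O[Si](C)(C)C)O2
F7 | step 13 | triethylsilyl enol ether of the 1,4-reduced enone 23 | COc1cc(C)c2c(c1)CC[C@@](C)(CC(=O)C[C@]1(C)CCC[C@]1(C)C(O[Si](CC)(CC)CC)=CCC(C)(C)O[Si](C)(C)C)O2
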